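**Retrosynthetic overview**

1. Target ⇐ diketone 40 by reduction of the C2 and C12 epoxy ketones; C9 acetate, C6 chloride (inversion of an allylic alcohol) and the γ-lactone (C8–C17 bond, Reformatsky closure onto O7) are installed just before.
2. The strategy rests on the cyclohexane ring (C1, C10–C14), which shares the trans C1–C10 bond with the ten-membered ring and carries the C1 quaternary methyl, the C11 methyl and oxygen at C12. It is disconnected by a Diels–Alder reaction into the ten-membered (E)-2-methyl enone 25 (C2 ketone, C1=C10) and (Z)-3-silyloxypenta-1,3-diene 27, forming C10–C11 and C1–C14.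
3. Enone 25 ⇐ Nozaki–Hiyama–Kishi closure of the C1–C2 bond from an (E)-alkenyl iodide and a cis-epoxy aldehyde; the C3/C4 oxirane comes from a Sharpless epoxidation before ring closure.
4. Acyclic chain ⇐ D-glucose (C6–C10), 2-bromoacrolein diethyl acetal (C4, C5, C16), Corey–Fuchs/MeI (C1, C15), Ando phosphonoacetate (C2, C3).
5. Ring order: C3/C4 oxirane, ten-membered carbocycle, cyclohexane (key step), C13/C14 oxirane, γ-lactone.

Key step: step 20

Remark: briarane numbering is used throughout; C8 of the cycloaddition precursor later becomes a ketone, so its configuration is a spectator and is taken as D-xylo (from D-glucose) with O8 as PMB, O7 as TES and O6/O9 as TBS ethers.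
Remark: 7 and 12 are anomeric mixtures, 24 is a C2-epimer mixture and 32–34 are mixtures at the CHBr carbon; each converges later, so these centres are left undefined in the SMILES.

**Route**

Step 1
Reactants: 1 diacetone-D-glucose
Product: 2 3-O-PMB diacetone-D-glucose
Conditions: NaH, PMBCl, Bu4NI (cat.), DMF, 0 °C to rt
Reagents that add atoms: 4-methoxybenzyl chloride, COc1ccc(CCl)cc1
Why: Williamson etherification of the only free hydroxyl (sugar O3, later O8) touches no stereocentre.

Step 2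
Reactants: 2 3-O-PMB diacetone-D-glucose
Product: 3 1,2-O-isopropylidene-3-O-PMB-α-D-xylo-pentodialdo-1,4-furanose (C10 aldehyde)
Conditions: H5IO6, EtOAc, rt
Reagents that add atoms: none
Why: Periodic acid should hydrolyse the more labile terminal acetonide and cleave the freed glycol in one pot (oxidative glycol cleavage), leaving C9 untouched.

Step 3
Reactants: 3 C10 aldehyde
Product: 4 1,1-dibromoalkene
Conditions: CBr4, PPh3, CH2Cl2, 0 °C
Reagents that add atoms: carbon tetrabromide, BrC(Br)(Br)Br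
Why: Corey–Fuchs dibromo-olefination runs without base, so the α-alkoxy aldehyde should not epimerise.

Step 4
Reactants: 4 1,1-dibromoalkene
Product: 6 methyl alkyne (C10≡C1–C15) on the 1,2-O-isopropylidene-3-O-PMB furanose, via lithium acetylide 5 (not isolated)
Conditions: n-BuLi (2.2 equiv), THF, −78 °C; then MeI, −78 °C to rt
Reagents that add atoms: iodomethane, CI
Why: Second stage of the Corey–Fuchs sequence (Br/Li exchange, Fritsch–Buttenberg–Wiechell shift) followed by C-methylation of the acetylide supplies C1 and C15.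

Step 5
Reactants: 6 methyl alkyne furanose acetonide
Product: 7 lactol diol (5,6,7-trideoxy-3-O-PMB-D-xylo-hept-5-ynofuranose)
Conditions: AcOH/H2O (3:1), 60 °C
Reagents that add atoms: none
Why: Acid hydrolysis of the 1,2-O-isopropylidene acetal unmasks the lactol carbon (C6) and O7, while the PMB ether and alkyne tolerate dilute acetic acid.

Step 6
Reactants: 7 lactol diol
Product: 8 2-hydroxy-γ-lactone (3-O-PMB-D-xylo-hept-5-ynono-1,4-lactone)
Conditions: Ag2CO3 on Celite, toluene, reflux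
Reagents that add atoms: none
Why: Fétizon oxidation is selective for the hemiacetal over the secondary alcohol.

Step 7
Reactants: 8 2-hydroxy-γ-lactone
Product: 9 2-O-TES lactone
Conditions: TESCl, imidazole, DMF, 0 °C
Reagents that add atoms: chlorotriethylsilane, CC[Si](Cl)(CC)CC
Why: Standard silylation gives O7 its own, selectively removable group.

Step 8
Reactants: 9 2-O-TES lactone, 10 2-bromoacrolein diethyl acetal
Product: 12 C6 hemiketal, via 3,3-diethoxyprop-1-en-2-yllithium 11 (not isolated)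
Conditions: 10, t-BuLi (2 equiv), Et2O, −78 °C; then 9, THF, −78 °C; NH4Cl
Reagents that add atoms: none
Why: Bromine–lithium exchange gives the 2-lithioacrolein acetal, and organolithium mono-addition to the γ-lactone stops at the lactolate at −78 °C, forming the C5–C6 bond.

Step 9
Reactants: 12 C6 hemiketal
Product: 14 6,9-diol with 6,7-syn configuration, via open-chain hydroxy enone 13 (not isolated)
Conditions: NaBH4, CeCl3·7H2O, EtOH, −40 °C
Reagents that add atoms: none
Why: Luche 1,2-reduction of the ring-opened ketone under Felkin–Anh control (C7 silyloxy group anti to hydride) should set C6 syn to O7, the configuration needed for later chloride inversion.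

Step 10
Reactants: 14 6,9-diol
Product: 15 6,9-bis-TBS ether
Conditions: TBSCl, imidazole, DMAP, DMF, 45 °C
Reagents that add atoms: tert-butyldimethylsilyl chloride, CC(C)(C)[Si](C)(C)Cl
Why: Silylation under non-Lewis-acidic conditions protects both secondary alcohols without disturbing the diethyl acetal.

Step 11
Reactants: 15 6,9-bis-TBS ether
Product: 17 (E)-alkenyl iodide (iodine on C1 and trans to C9), via alkenylzirconocene chloride 16 (not isolated)
Conditions: Cp2Zr(H)Cl, THF, rt; then I2, 0 °C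
Reagents that add atoms: iodine, II
Why: Schwartz hydrozirconation adds syn with zirconium at the methyl-bearing alkyne carbon distal to the C9 silyl ether, and iodinolysis with retention fixes the later E enone geometry; the hindered 1,1-disubstituted alkene should react more slowly.

Step 12
Reactants: 17 (E)-alkenyl iodide acetal
Product: 18 C4 enal
Conditions: 10% aq. oxalic acid on SiO2, CH2Cl2, rt
Reagents that add atoms: water, O
Why: The α,β-unsaturated acetal hydrolyses under conditions mild enough to keep the TES and TBS ethers.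

Step 13
Reactants: 18 C4 enal
Product: 19 ethyl (Z)-dienoate (C2 ester, Z C3=C4)
Conditions: (PhO)2P(O)CH2CO2Et, NaH, THF, −78 °C
Reagents that add atoms: ethyl 2-(diphenoxyphosphoryl)acetate, CCOC(=O)CP(=O)(Oc1ccccc1)Oc1ccccc1
Why: Ando's Z-selective Horner–Wadsworth–Emmons olefination of the non-enolisable enal brings in C2 and C3 with the cis geometry required for the cis oxirane.

Step 14
Reactants: 19 ethyl (Z)-dienoate
Product: 20 (Z)-allylic alcohol
Conditions: DIBAL-H, CH2Cl2, −78 °C
Reagents that add atoms: none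
Why: 1,2-Reduction of the enoate keeps the Z alkene and tolerates the alkenyl iodide at low temperature.

Step 15
Reactants: 20 (Z)-allylic alcohol
Product: 21 cis-epoxy alcohol (3S,4R)
Conditions: Ti(OiPr)4, L-(+)-DET, t-BuOOH, 4 Å MS, CH2Cl2, −20 °C
Reagents that add atoms: tert-butyl hydroperoxide, CC(C)(C)OO
Why: Sharpless asymmetric epoxidation with L-(+)-tartrate delivers oxygen to the face giving (3S,4R), stereospecifically cis from the Z alkene, and only the allylic alkene reacts.

Step 16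
Reactants: 21 cis-epoxy alcohol
Product: 22 cis-epoxy aldehyde
Conditions: Dess–Martin periodinane, NaHCO3, CH2Cl2, 0 °C
Reagents that add atoms: none
Why: Buffered Dess–Martin oxidation gives the aldehyde without epimerising C3.

Step 17
Reactants: 22 cis-epoxy aldehyde
Product: 24 ten-membered allylic alcohol (C2 epimers), via alkenylchromium(III) dichloride 23 (not isolated)
Conditions: CrCl2 (8 equiv), NiCl2 (cat.), DMSO/THF, rt, 2 mM, slow addition
Reagents that add atoms: none
Why: Nozaki–Hiyama–Kishi macrocyclisation forms C1–C2 with retention of the E alkenyl geometry and aldehyde chemoselectivity; the new C2 carbinol is oxidised next, so its configuration is irrelevant.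

Step 18
Reactants: 24 ten-membered allylic alcohol
Product: 25 ten-membered (E)-2-methyl enone with C3/C4 oxirane and C5 methylidene
Conditions: Dess–Martin periodinane, NaHCO3, CH2Cl2, 0 °C to rt
Reagents that add atoms: none
Why: Oxidation of both C2 epimers converges on the enone without touching the E alkene or the oxirane.

Step 19
Reactants: 26 ethyl vinyl ketone
Product: 27 (Z)-3-(trimethylsilyloxy)penta-1,3-diene
Conditions: TMSOTf, Et3N, Et2O, 0 °C
Reagents that add atoms: trimethylsilyl trifluoromethanesulfonate, C[Si](C)(C)OS(=O)(=O)C(F)(F)F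
Why: Soft enolisation towards the ethyl group should give mainly the Z silyl dienol ether.

Step 20
Reactants: 25 ten-membered (E)-2-methyl enone, 27 (Z)-3-(trimethylsilyloxy)penta-1,3-diene
Product: 28 bicyclic C12 silyl enol ether (trans C1–C10 fusion; C1, C10, C11 set)
Conditions: MAD [MeAl(O-2,6-tBu2-4-MeC6H2)2] (1.2 equiv), toluene, −78 to −20 °C; Et3N quench
Reagents that add atoms: none
Why: Proposed new method: a Lewis-acid-promoted, asynchronous [4+2] cycloaddition in which the enol-ether terminus C11 of 27 bonds to the enone β-carbon C10 and the vinyl terminus C14 to C1, placing the silyloxy carbon C12 para to the acyl-bearing C1; the closest known reactions are Lewis-acid Diels–Alder additions of 2-silyloxydienes to 2-methylcycloalk-2-enones and cycloadditions of strained (E)-cycloalkenes, neither shown on a ten-membered (E)-2-methyl enone. The six-membered ring closes by intermolecular annulation onto the preformed macrocycle, both σ bonds forming suprafacially on one alkene face, so the E geometry becomes the trans C1–C10 fusion and the C1 quaternary centre. C10 and C1 are set by attack on the outer face of the planar-chiral enone: A(1,3) strain with the C1 methyl holds H9 in the alkene plane, the ring chain (C8, C3) then covers the inner face and the C9 silyloxy group takes the outside position on the open face. C11 is set by the carbonyl-exo transition state, in which the outside methyl of the Z diene ends cis to the C1 methyl and C9; the α-methyl group and the bulky aryloxide ligands on the complexed C2 carbonyl should disfavour the carbonyl-endo alternative. The step needs regio-, face- and exo-selectivity and survival of the oxirane and silyl enol ether, which the para-directing silyloxy group, the ring conformation and a halide-free aprotic Lewis acid are meant to secure. Twist strain of the E-cycloalkenone should help this hindered trisubstituted dienophile react.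

Step 21
Reactants: 28 bicyclic C12 silyl enol ether
Product: 29 C12 enone (C13=C14)
Conditions: Pd(OAc)2 (1.1 equiv), MeCN, rt
Reagents that add atoms: none
Why: Saegusa–Ito oxidation; the C13 palladium enolate can only β-eliminate towards C14.

Step 22
Reactants: 29 C12 enone
Product: 30 13α,14α-epoxy-12-ketone
Conditions: t-BuOOH, DBU, CH2Cl2, 0 °C
Reagents that add atoms: tert-butyl hydroperoxide, CC(C)(C)OO
Why: Weitz–Scheffer nucleophilic epoxidation touches only the enone, and hydroperoxide should add to C14 anti to the adjacent angular C1 methyl, as with steroidal 1-en-3-ones.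

Step 23
Reactants: 30 13α,14α-epoxy-12-ketone
Product: 31 C7 alcohol
Conditions: HF·pyridine, pyridine, THF, 0 °C
Reagents that add atoms: none
Why: Buffered fluoride should cleave the secondary TES ether well before the two TBS ethers.

Step 24
Reactants: 31 C7 alcohol
Product: 32 C7 2-bromopropanoate
Conditions: 2-bromopropanoyl bromide, pyridine, CH2Cl2, −20 °C
Reagents that add atoms: 2-bromopropanoyl bromide, CC(Br)C(=O)Br
Why: O-Acylation of the only free hydroxyl attaches the C17–C19 unit to the future lactone oxygen.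

Step 25
Reactants: 32 C7 2-bromopropanoate
Product: 33 C8 alcohol
Conditions: DDQ, CH2Cl2/pH 7 buffer, 0 °C
Reagents that add atoms: none
Why: Oxidative PMB cleavage under neutral conditions spares the oxiranes, silyl ethers and bromo ester.

Step 26
Reactants: 33 C8 alcohol
Product: 34 C8 ketone
Conditions: Dess–Martin periodinane, NaHCO3, CH2Cl2, 0 °C
Reagents that add atoms: none
Why: Mild oxidation gives the α-acyloxy ketone without enolising C7 or C9.

Step 27
Reactants: 34 C8 ketone
Product: 36 γ-lactone with C8 tertiary alcohol and C17 methyl, via bromozinc ester enolate 35 (not isolated)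
Conditions: activated Zn (Zn–Cu), THF, 0 °C to rt
Reagents that add atoms: none
Why: Intramolecular Reformatsky reaction; the tethered zinc enolate can reach only the adjacent C8 carbonyl, an anti C6–C7–C8–C9 ring segment should give the trans-fused lactone with 8-OH cis to C6, and the C17 methyl should settle anti to C9 (this centre remains epimerisable).

Step 28
Reactants: 36 γ-lactone bis-TBS ether
Product: 37 C6 allylic alcohol
Conditions: HF·pyridine, THF, 0 °C to rt
Reagents that add atoms: none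
Why: The allylic O6 silyl ether is far less hindered than the O9 ether flanked by quaternary C8, so it should be cleaved selectively.

Step 29
Reactants: 37 C6 allylic alcohol
Product: 38 C6 allylic chloride (inverted)
Conditions: PPh3, hexachloroacetone, CH2Cl2, −20 to 0 °C
Reagents that add atoms: hexachloroacetone, ClC(Cl)(Cl)C(=O)C(Cl)(Cl)Cl
Why: Magid's allylic chlorination proceeds by SN2 displacement of the alkoxyphosphonium with inversion and little allylic transposition, setting C6.

Step 30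
Reactants: 38 C6 allylic chloride
Product: 39 C9 alcohol
Conditions: Et3N·3HF, MeCN, 45 °C
Reagents that add atoms: none
Why: Mildly acidic fluoride removes the remaining hindered TBS ether without displacing the allylic chloride or opening the lactone.

Step 31
Reactants: 39 C9 alcohol
Product: 40 C9 acetate (2,12-diketone)
Conditions: Ac2O, Et3N, DMAP (cat.), CH2Cl2, 0 °C to rt
Reagents that add atoms: acetic anhydride, CC(=O)OC(C)=O
Why: Only the secondary C9 hydroxyl acylates; the tertiary C8 hydroxyl is inert under these conditions.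

Step 32
Reactants: 40 C9 acetate diketone
Product: 41 CNP0314105.1 (target)
Conditions: NaBH4, CeCl3·7H2O, MeOH, −78 to −40 °C
Reagents that add atoms: none
Why: Luche reduction of both epoxy ketones: at C12 hydride should enter from the α face, away from the C11 methyl and the β ring substituents, giving the 12β-alcohol trans to the oxirane; at C2 the cerium-chelated epoxy ketone should give the erythro (2S) epoxy alcohol; acetate, lactone and allylic chloride should survive.

**Compound list**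

1 | 1,2:5,6-di-O-isopropylidene-α-D-glucofuranose | CC1(C)O[C@H]2O[C@@H]([C@H](O)[C@H]2O1)[C@H]1COC(C)(C)O1 | starting material
2 | 3-O-(4-methoxybenzyl)-1,2:5,6-di-O-isopropylidene-α-D-glucofuranose | CC1(C)O[C@H]2O[C@@H]([C@H](OCc3ccc(OC)cc3)[C@H]2O1)[C@H]1COC(C)(C)O1 | intermediate
3 | 1,2-O-isopropylidene-3-O-PMB-α-D-xylo-pentodialdo-1,4-furanose | CC1(C)O[C@H]2O[C@@H]([C@H](OCc3ccc(OC)cc3)[C@H]2O1)C=O | intermediate
4 | 1,1-dibromoalkene from 3 | CC1(C)O[C@H]2O[C@@H]([C@H](OCc3ccc(OC)cc3)[C@H]2O1)C=C(Br)Br | intermediate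
5 | lithium acetylide | CC1(C)O[C@H]2O[C@@H]([C@H](OCc3ccc(OC)cc3)[C@H]2O1)C#C[Li] | intermediate (not isolated)
6 | 5,6,7-trideoxy-1,2-O-isopropylidene-3-O-PMB-α-D-xylo-hept-5-ynofuranose | CC1(C)O[C@H]2O[C@@H]([C@H](OCc3ccc(OC)cc3)[C@H]2O1)C#CC | intermediate
7 | 5,6,7-trideoxy-3-O-PMB-D-xylo-hept-5-ynofuranose (anomers) | OC1O[C@@H]([C@H](OCc2ccc(OC)cc2)[C@H]1O)C#CC | intermediate
8 | 5,6,7-trideoxy-3-O-PMB-D-xylo-hept-5-ynono-1,4-lactone | O=C1O[C@@H]([C@H](OCc2ccc(OC)cc2)[C@H]1O)C#CC | intermediate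
9 | 2-O-TES derivative of lactone 8 | O=C1O[C@@H]([C@H](OCc2ccc(OC)cc2)[C@H]1O[Si](CC)(CC)CC)C#CC | intermediate
10 | 2-bromoacrolein diethyl acetal (2-bromo-3,3-diethoxyprop-1-ene) | C=C(Br)C(OCC)OCC | starting material
11 | 3,3-diethoxyprop-1-en-2-yllithium | C=C([Li])C(OCC)OCC | intermediate (not isolated)
12 | C6 hemiketal (anomers) carrying the 3,3-diethoxyprop-1-en-2-yl group | CCOC(OCC)C(=C)C1(O)O[C@@H]([C@H](OCc2ccc(OC)cc2)[C@H]1O[Si](CC)(CC)CC)C#CC | intermediate
13 | open-chain C6 ketone (C9 hydroxy enone) | CCOC(OCC)C(=C)C(=O)[C@H](O[Si](CC)(CC)CC)[C@@H](OCc1ccc(OC)cc1)[C@H](O)C#CC | intermediate (not isolated)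
14 | acyclic 6,9-diol (O7 TES, O8 PMB, C4 diethyl acetal, C10≡C1 alkyne) | CCOC(OCC)C(=C)[C@@H](O)[C@H](O[Si](CC)(CC)CC)[C@@H](OCc1ccc(OC)cc1)[C@H](O)C#CC | intermediate
15 | 6,9-bis-TBS ether of 14 | CCOC(OCC)C(=C)[C@@H](O[Si](C)(C)C(C)(C)C)[C@H](O[Si](CC)(CC)CC)[C@@H](OCc1ccc(OC)cc1)[C@H](O[Si](C)(C)C(C)(C)C)C#CC | intermediate
16 | alkenylzirconocene chloride (Zr on C1) | CCOC(OCC)C(=C)[C@@H](O[Si](C)(C)C(C)(C)C)[C@H](O[Si](CC)(CC)CC)[C@@H](OCc1ccc(OC)cc1)[C@H](O[Si](C)(C)C(C)(C)C)/C=C(/[Zr](Cl)(C1C=CC=C1)C1C=CC=C1)C | intermediate (not isolated)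
17 | (E)-alkenyl iodide (C1 iodide) with C4 diethyl acetal | CCOC(OCC)C(=C)[C@@H](O[Si](C)(C)C(C)(C)C)[C@H](O[Si](CC)(CC)CC)[C@@H](OCc1ccc(OC)cc1)[C@H](O[Si](C)(C)C(C)(C)C)/C=C(/I)C | intermediate
18 | C4 enal | O=CC(=C)[C@@H](O[Si](C)(C)C(C)(C)C)[C@H](O[Si](CC)(CC)CC)[C@@H](OCc1ccc(OC)cc1)[C@H](O[Si](C)(C)C(C)(C)C)/C=C(/I)C | intermediate
19 | ethyl (Z)-dienoate (C2 ester) | CCOC(=O)/C=C\C(=C)[C@@H](O[Si](C)(C)C(C)(C)C)[C@H](O[Si](CC)(CC)CC)[C@@H](OCc1ccc(OC)cc1)[C@H](O[Si](C)(C)C(C)(C)C)/C=C(/I)C | intermediate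
20 | (Z)-allylic alcohol (C2 carbinol) | OC/C=C\C(=C)[C@@H](O[Si](C)(C)C(C)(C)C)[C@H](O[Si](CC)(CC)CC)[C@@H](OCc1ccc(OC)cc1)[C@H](O[Si](C)(C)C(C)(C)C)/C=C(/I)C | intermediate
21 | (3S,4R)-cis-epoxy alcohol | OC[C@@H]1O[C@@H]1C(=C)[C@@H](O[Si](C)(C)C(C)(C)C)[C@H](O[Si](CC)(CC)CC)[C@@H](OCc1ccc(OC)cc1)[C@H](O[Si](C)(C)C(C)(C)C)/C=C(/I)C | intermediate
22 | cis-epoxy aldehyde (C2 aldehyde, C1 alkenyl iodide) | O=C[C@@H]1O[C@@H]1C(=C)[C@@H](O[Si](C)(C)C(C)(C)C)[C@H](O[Si](CC)(CC)CC)[C@@H](OCc1ccc(OC)cc1)[C@H](O[Si](C)(C)C(C)(C)C)/C=C(/I)C | intermediate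
23 | alkenylchromium(III) dichloride | O=C[C@@H]1O[C@@H]1C(=C)[C@@H](O[Si](C)(C)C(C)(C)C)[C@H](O[Si](CC)(CC)CC)[C@@H](OCc1ccc(OC)cc1)[C@H](O[Si](C)(C)C(C)(C)C)/C=C(/[Cr](Cl)Cl)C | intermediate (not isolated)
24 | ten-membered (E)-allylic alcohol (C2 epimers) with C3/C4 oxirane and C5 methylidene | C=C1[C@H]2O[C@H]2C(O)/C(C)=C/[C@@H](O[Si](C)(C)C(C)(C)C)[C@H](OCc3ccc(OC)cc3)[C@@H](O[Si](CC)(CC)CC)[C@@H]1O[Si](C)(C)C(C)(C)C | intermediate
25 | ten-membered (E)-2-methyl enone (C2 ketone, C1=C10; O6 TBS, O7 TES, O8 PMB, O9 TBS) | C=C1[C@H]2O[C@H]2C(=O)/C(C)=C/[C@@H](O[Si](C)(C)C(C)(C)C)[C@H](OCc3ccc(OC)cc3)[C@@H](O[Si](CC)(CC)CC)[C@@H]1O[Si](C)(C)C(C)(C)C | intermediate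
26 | ethyl vinyl ketone (pent-1-en-3-one) | CCC(=O)C=C | starting material
27 | (Z)-3-(trimethylsilyloxy)penta-1,3-diene | C=C/C(O[Si](C)(C)C)=C/C | intermediate
28 | bicyclic C12 trimethylsilyl enol ether (Diels–Alder adduct) | C=C1[C@H]2O[C@H]2C(=O)[C@]2(C)[C@H]([C@@H](C)C(O[Si](C)(C)C)=CC2)[C@@H](O[Si](C)(C)C(C)(C)C)[C@H](OCc3ccc(OC)cc3)[C@@H](O[Si](CC)(CC)CC)[C@@H]1O[Si](C)(C)C(C)(C)C | intermediate
29 | C12 enone (C13=C14) | C=C1[C@H]2O[C@H]2C(=O)[C@]2(C)[C@H]([C@@H](C)C(=O)C=C2)[C@@H](O[Si](C)(C)C(C)(C)C)[C@H](OCc3ccc(OC)cc3)[C@@H](O[Si](CC)(CC)CC)[C@@H]1O[Si](C)(C)C(C)(C)C | intermediate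
30 | 13α,14α-epoxy-12-ketone | C=C1[C@H]2O[C@H]2C(=O)[C@]2(C)[C@H]([C@@H](C)C(=O)[C@@H]3O[C@@H]32)[C@@H](O[Si](C)(C)C(C)(C)C)[C@H](OCc3ccc(OC)cc3)[C@@H](O[Si](CC)(CC)CC)[C@@H]1O[Si](C)(C)C(C)(C)C | intermediate
31 | C7 alcohol | C=C1[C@H]2O[C@H]2C(=O)[C@]2(C)[C@H]([C@@H](C)C(=O)[C@@H]3O[C@@H]32)[C@@H](O[Si](C)(C)C(C)(C)C)[C@H](OCc3ccc(OC)cc3)[C@@H](O)[C@@H]1O[Si](C)(C)C(C)(C)C | intermediate
32 | C7 2-bromopropanoate | C=C1[C@H]2O[C@H]2C(=O)[C@]2(C)[C@H]([C@@H](C)C(=O)[C@@H]3O[C@@H]32)[C@@H](O[Si](C)(C)C(C)(C)C)[C@H](OCc3ccc(OC)cc3)[C@@H](OC(=O)C(C)Br)[C@@H]1O[Si](C)(C)C(C)(C)C | intermediate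
33 | C8 alcohol | C=C1[C@H]2O[C@H]2C(=O)[C@]2(C)[C@H]([C@@H](C)C(=O)[C@@H]3O[C@@H]32)[C@@H](O[Si](C)(C)C(C)(C)C)[C@H](O)[C@@H](OC(=O)C(C)Br)[C@@H]1O[Si](C)(C)C(C)(C)C | intermediate
34 | C8 ketone | C=C1[C@H]2O[C@H]2C(=O)[C@]2(C)[C@H]([C@@H](C)C(=O)[C@@H]3O[C@@H]32)[C@@H](O[Si](C)(C)C(C)(C)C)C(=O)[C@@H](OC(=O)C(C)Br)[C@@H]1O[Si](C)(C)C(C)(C)C | intermediate
35 | bromozinc ester enolate | C=C1[C@H]2O[C@H]2C(=O)[C@]2(C)[C@H]([C@@H](C)C(=O)[C@@H]3O[C@@H]32)[C@@H](O[Si](C)(C)C(C)(C)C)C(=O)[C@@H](OC(O[Zn]Br)=CC)[C@@H]1O[Si](C)(C)C(C)(C)C | intermediate (not isolated)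
36 | γ-lactone with 8-hydroxy and 17-methyl groups (6,9-bis-TBS) | C=C1[C@H]2O[C@H]2C(=O)[C@]2(C)[C@H]([C@@H](C)C(=O)[C@@H]3O[C@@H]32)[C@@H](O[Si](C)(C)C(C)(C)C)[C@]2(O)[C@@H](C)C(=O)O[C@H]2[C@@H]1O[Si](C)(C)C(C)(C)C | intermediate
37 | C6 allylic alcohol | C=C1[C@H]2O[C@H]2C(=O)[C@]2(C)[C@H]([C@@H](C)C(=O)[C@@H]3O[C@@H]32)[C@@H](O[Si](C)(C)C(C)(C)C)[C@]2(O)[C@@H](C)C(=O)O[C@H]2[C@@H]1O | intermediate
38 | C6 allylic chloride | C=C1[C@H]2O[C@H]2C(=O)[C@]2(C)[C@H]([C@@H](C)C(=O)[C@@H]3O[C@@H]32)[C@@H](O[Si](C)(C)C(C)(C)C)[C@]2(O)[C@@H](C)C(=O)O[C@H]2[C@H]1Cl | intermediate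
39 | C9 alcohol | C=C1[C@H]2O[C@H]2C(=O)[C@]2(C)[C@H]([C@@H](C)C(=O)[C@@H]3O[C@@H]32)[C@@H](O)[C@]2(O)[C@@H](C)C(=O)O[C@H]2[C@H]1Cl | intermediate
40 | C9 acetate, 2,12-diketone | C=C1[C@H]2O[C@H]2C(=O)[C@]2(C)[C@H]([C@@H](C)C(=O)[C@@H]3O[C@@H]32)[C@@H](OC(C)=O)[C@]2(O)[C@@H](C)C(=O)O[C@H]2[C@H]1Cl | intermediate
41 | CNP0314105.1 | C=C1[C@H]2O[C@H]2[C@@H](O)[C@]2(C)[C@H]([C@@H](C)[C@@H](O)[C@@H]3O[C@@H]32)[C@@H](OC(C)=O)[C@]2(O)[C@@H](C)C(=O)O[C@H]2[C@H]1Cl | target

**Step count and risks**

Total step count: 32. Longest linear sequence: 31 steps (steps 1–18 and 20–32; step 19 makes the diene).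

Steps most likely to fail:

1. Step 20 (Diels–Alder, proposed new method). The hindered trisubstituted dienophile may not react, the diene may approach the wrong face or in the carbonyl-endo sense, or the Lewis acid may open the oxirane. The fallback sets out from 25 and 26 and replaces the cycloaddition by a stepwise anionic Michael–Michael annulation. Ethyl vinyl ketone 26 is deprotonated with LDA (THF, −78 °C) to the lithium dienolate F1, which adds through its α-carbon to C10 of 25; the resulting C1 enolate then closes onto the vinyl ketone terminus to give, after quench, the saturated 12-ketone F2. C11 lies α to that ketone and can be equilibrated if the kinetic epimer is wrong. Kinetic enolisation of F2 at C13 (LiHMDS, TMSCl, −78 °C) returns to the route at 28.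

2. Step 17 (NHK macrocyclisation). Oligomerisation, chromium(II) reduction of the epoxy aldehyde or ring strain may prevent closure. The fallback sets out from 22 and closes the same bond by acylation instead of carbonyl addition. Pinnick oxidation (NaClO2, NaH2PO4, 2-methyl-2-butene) gives the epoxy acid F3; Pd-catalysed stannylation with hexamethylditin gives the alkenylstannane acid F4; Ghosez's reagent gives the acid chloride F5; intramolecular Stille acylation (Pd2(dba)3, tri(2-furyl)phosphine, high dilution) delivers the enone directly, rejoining at 25 and making step 18 unnecessary.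

3. Step 27 (Reformatsky lactonisation). The tethered enolate may attack the wrong carbonyl face (cis-fused or C8-epimeric lactone), or zinc may reduce an epoxy ketone. The fallback sets out from 30 and lets an external reagent choose the ketone face. DDQ gives the C8 alcohol F6 with O7 still silylated; Dess–Martin oxidation gives the C8 ketone F7; an intermolecular Reformatsky reaction with ethyl 2-bromopropanoate and zinc gives the hydroxy ester F8 by attack on the outer face of the ring; HF·pyridine then frees O7 and the hydroxy ester lactonises, rejoining at 36.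

**Further compounds**

F1 | step 20 | lithium penta-1,3-dien-3-olate (dienolate of ethyl vinyl ketone) | C=CC(O[Li])=CC
F2 | step 20 | saturated bicyclic 12-ketone (C13 and C14 methylene) | C=C1[C@H]2O[C@H]2C(=O)[C@]2(C)[C@H]([C@@H](C)C(=O)CC2)[C@@H](O[Si](C)(C)C(C)(C)C)[C@H](OCc3ccc(OC)cc3)[C@@H](O[Si](CC)(CC)CC)[C@@H]1O[Si](C)(C)C(C)(C)C
F3 | step 17 | cis-epoxy carboxylic acid with C1 alkenyl iodide | OC(=O)[C@@H]1O[C@@H]1C(=C)[C@@H](O[Si](C)(C)C(C)(C)C)[C@H](O[Si](CC)(CC)CC)[C@@H](OCc1ccc(OC)cc1)[C@H](O[Si](C)(C)C(C)(C)C)/C=C(/I)C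
F4 | step 17 | cis-epoxy carboxylic acid with C1 trimethylstannyl alkene | OC(=O)[C@@H]1O[C@@H]1C(=C)[C@@H](O[Si](C)(C)C(C)(C)C)[C@H](O[Si](CC)(CC)CC)[C@@H](OCc1ccc(OC)cc1)[C@H](O[Si](C)(C)C(C)(C)C)/C=C(/[Sn](C)(C)C)C
F5 | step 17 | cis-epoxy acid chloride with C1 trimethylstannyl alkene | ClC(=O)[C@@H]1O[C@@H]1C(=C)[C@@H](O[Si](C)(C)C(C)(C)C)[C@H](O[Si](CC)(CC)CC)[C@@H](OCc1ccc(OC)cc1)[C@H](O[Si](C)(C)C(C)(C)C)/C=C(/[Sn](C)(C)C)C
F6 | step 27 | C8 alcohol with O7 TES ether | C=C1[C@H]2O[C@H]2C(=O)[C@]2(C)[C@H]([C@@H](C)C(=O)[C@@H]3O[C@@H]32)[C@@H](O[Si](C)(C)C(C)(C)C)[C@H](O)[C@@H](O[Si](CC)(CC)CC)[C@@H]1O[Si](C)(C)C(C)(C)C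
F7 | step 27 | C8 ketone with O7 TES ether | C=C1[C@H]2O[C@H]2C(=O)[C@]2(C)[C@H]([C@@H](C)C(=O)[C@@H]3O[C@@H]32)[C@@H](O[Si](C)(C)C(C)(C)C)C(=O)[C@@H](O[Si](CC)(CC)CC)[C@@H]1O[Si](C)(C)C(C)(C)C
F8 | step 27 | C8 tertiary alcohol bearing the ethyl propanoate side chain (Reformatsky adduct) | C=C1[C@H]2O[C@H]2C(=O)[C@]2(C)[C@H]([C@@H](C)C(=O)[C@@H]3O[C@@H]32)[C@@H](O[Si](C)(C)C(C)(C)C)[C@](O)([C@@H](C)C(=O)OCC)[C@@H](O[Si](CC)(CC)CC)[C@@H]1O[Si](C)(C)C(C)(C)C
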